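The runs come from a simulation for substances that don't exist; scatter was added.

Count what is left.

| flask | starting material | free catalyst | target | time |
|---|---|---|---|---|
| dusk | 200 mM | 2.00 mM |  |  |
| spring | 200 mM | 2.00 mM | 100 mM |  |
| dawn | 200 mM | 4.00 mM |  |  |
| winter | 400 mM | 2.00 mM |  |  |
| midnight | 920 mM | 2.00 mM |  | 230 h |

| run | time / h | [target] / mM |
|---|---|---|
| dusk run | 9.2 | 11.7 |
| dusk run | 21 | 25.0 |
| dusk run | 46 | 51.4 |
| dusk run | 100 | 95.2 |
| dusk run | 230 | 156.3 |
| spring run | 9.2 | 111.6 |
| spring run | 21 | 125.1 |
| spring run | 46 | 152.1 |
| spring run | 100 | 196.4 |
| spring run | 230 | 257.6 |
| dawn run | 9.2 | 35.2 |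
| dawn run | 21 | 71.4 |
| dawn run | 46 | 125.4 |
| dawn run | 100 | 177.3 |
| dawn run | 230 | 199.1 |
| winter run | 9.2 | 21.9 |
| winter run | 21 | 46.8 |
| winter run | 46 | 94.9 |
| winter run | 100 | 181.4 |
| winter run | 230 | 306.9 |

(each reading ± 0.6 mM)

1. how the opening rate goes with [starting material] round the charge of the dusk run: the exponent of the rate at two percent of starting material gone to target (one fixed amount of target, the same in the runs compared)
2. how the opening rate goes with [free catalyst] round the charge of the dusk run: the exponent of the rate at two percent of starting material gone to target
3. target in the midnight run at 230 h, as a share of the starting material charged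

- Overall: starting material -> target, with free catalyst as catalyst.
- Constant volume, constant temperature.
- What is held in complexes is read along with the free species.
- An order is taken over about fifteen percent of the charge, up and down.

For a run, take f, the fraction of starting material left at 230 h, and its depth L = −ln f. The spring run gained 158 mM by then on top of its added target and the dusk run made 156.3 mM, so these readings show no effect of the added target on the rate.

Turn the question round. With the catalyst full of starting material, each flask charged with 2.00 mM of it would make the same amount of target per hour, the winter run would read 156.3 mM at 230 h, and the midnight run would reach 17.0% of its charge. The winter run read 306.9 mM, about twice the dusk value. So the dusk and winter runs stand near the other end, the pseudo-first-order one, where L at one time and one catalyst charge is the same for any charge of starting material. Yet L slips, from 1.52 in the dusk run to 1.46 in the winter run, and this slip is read with a scatter of about 0.0137 in L.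

Call K, the bending charge, the target gained per unit of L lost:

K = [c(target, winter) − c(target, dusk)] / [L(dusk) − L(winter)] = 2380 mM

This reckoning takes L + c(target)/K as constant between charges at one time and one catalyst charge:

B = L(dusk) + c(target, dusk)/K = 1.59

In this reckoning the order in starting material round the dusk charge is 0.923. For the midnight run, begin from the dusk f and repeat:

f = exp(−B + c(target)/K), with c(target) the share made times 920 mM

f = 0.277, then 0.271, then 0.271

That gives 72.9% made. At 125.4 mM against 51.4 mM after 46 h, L in the dawn run is 3.32 times that in the dusk run, for twice the catalyst, an exponent of 1.73 averaged over the whole step.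

The forecast gives 0.88, 1.7 and 71%, 1.9 percentage points below this reckoning, and reads the creeping rate constant as one “which suggests mild saturation”.

The midnight run gives 71.4%; round the charge of the dusk run, the opening orders are 0.92 in starting material and 2.3 in free catalyst.

    free catalyst + starting material ⇌ catalyst-substrate complex, settled at all times (0.5800 L mol⁻¹)
    catalyst-substrate complex → target + free catalyst (13.61 h⁻¹)
    free catalyst + impurity → spent catalyst

In the midnight run, impurity spends 1.10 mM of the 2.00 mM of free catalyst charged, leaving 0.900 mM as free catalyst and catalyst-substrate complex together. Taken from the dusk run to the midnight run, K comes to 1860 mM. At one catalyst charge the rule makes the time to half of the charge go as ln 2 + charge/(2K), so the 106 h of the dusk run becomes 113 h for the winter run, which stands at 114 h.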